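In briarane numbering (C1 quaternary ring-fusion carbon, C10 ring-fusion CH, C11=C12 alkene, C14 acetoxy carbon), the cyclohexene ring is disconnected across C1–C10 and C12–C13. The key step exploits the 1,3-relationship of the C14 oxygen and C12: C14 is a ketone whose α-carbons are C1 and C13, and C10–C11(CH3)–C12 is a 2-methyl-2-enal. A catalytic asymmetric Michael addition/aldol condensation ([3+3]) of two acyclic achiral components, methyl 2-methylacetoacetate and (E)-4,4-dimethoxy-2-methylbut-2-enal, thus forms the ring with its C1 and C10 stereocentres in one operation. The C2 acetyl and C9 aldehyde handles then carry the lactone unit and close the ten-membered ring by a C3–C4 aldol.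

Key step: step 2

Numbering used throughout: C1 (CH3 = C15), C2 (OAc), C3, C4 (butyrate), C5 (bearing C16H2OAc)=C6, C7 (lactone O), C8 (OH), C9 (OAc), C10, C11 (CH3 = C20)=C12, C13, C14 (OAc); lactone C17 (CH3 = C18), C19 (C=O).

Remark (assumption): the absolute sense of induction of the cinchona catalyst (step 2) and of the ProPhenol ligand (step 12) is assigned by analogy with simpler aldehydes; should either be opposite, the quinine-derived pseudoenantiomer or the (R,R)-ligand is used.

Step 1
Reactants: 1 2,2-dimethoxyacetaldehyde (60% aqueous solution); 2 2-(triphenylphosphoranylidene)propanal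
Product: 3 (E)-4,4-dimethoxy-2-methylbut-2-enal
Conditions: CH2Cl2/H2O, rt
Reagents that add atoms: none
Why: Wittig olefination with a formyl-stabilised ylide is reliably E-selective and leaves the acetal as the latent C9 aldehyde.

Step 2
Reactants: 3 (E)-4,4-dimethoxy-2-methylbut-2-enal; 4 methyl 2-methyl-3-oxobutanoate
Product: 6 methyl (1R,5R,6S)-6-(dimethoxymethyl)-1,5-dimethyl-2-oxocyclohex-3-ene-1-carboxylate, via Michael adduct keto-aldehyde 5 (not isolated)
Conditions: 9-O-(9-phenanthryl)cupreidine (10 mol%), CH2Cl2 (2 M), rt; then pyrrolidine, AcOH (20 mol% each), 4 Å molecular sieves, 40 °C (one pot)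
Reagents that add atoms: none
Why: The quinuclidine of the bifunctional cinchona base deprotonates 4 and the hydrogen-bonded enolate adds through C1 to the β-carbon C10 of enal 3 (Michael addition, C1–C10 bond, adduct 5), after which pyrrolidinium acetate turns the methyl ketone into its enamine, whose carbon C13 attacks the C12 aldehyde and water is lost (aldol condensation, C12–C13 bond formed as the C12=C13 enone). The closest known reaction type is the organocatalytic Michael addition of α-substituted β-keto esters to α,β-unsaturated aldehydes followed by Robinson-type aldol condensation, a formal carbo-[3+3] cyclohexenone annulation. The six-membered ring closes in a 6-(enolendo)-exo-trig aldol mode. C1 and C10 are both set in the Michael event by the catalyst, which shields one enolate face with its phenanthryl ether while its 6'-hydroxyl orients the enal, an open transition state with the acetal-bearing C9 anti to the ester being expected to give the (1R,10S) pair (C15 methyl cis to C9), whereas C11 is set by equilibration under the amine/acid conditions to the trans arrangement drawn and is erased in step 3. The step needs conjugate C-alkylation rather than 1,2-addition or O-alkylation and a single aldol regiochemistry, which are secured by the soft stabilised enolate, by the acetal-activated enal and by the fact that after the Michael event only C13 can act as aldol donor (C1 is quaternary and the ester cannot enolise toward C12).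

Step 3
Reactants: 6 methyl (1R,5R,6S)-6-(dimethoxymethyl)-1,5-dimethyl-2-oxocyclohex-3-ene-1-carboxylate
Product: 7 methyl (1R,6S)-6-(dimethoxymethyl)-1,5-dimethyl-2-oxocyclohex-4-ene-1-carboxylate
Conditions: KHMDS, THF, −78 °C; then AcOH, −78 °C
Reagents that add atoms: none
Why: Kinetic deconjugation works because the only acidic site is the γ-hydrogen on C11 (C1 is quaternary) and kinetic α-protonation of the extended dienolate at C13 places the alkene at C11=C12 as in the target.

Step 4
Reactants: 7 methyl (1R,6S)-6-(dimethoxymethyl)-1,5-dimethyl-2-oxocyclohex-4-ene-1-carboxylate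
Product: 8 methyl (1R,2S,6S)-6-(dimethoxymethyl)-2-hydroxy-1,5-dimethylcyclohex-4-ene-1-carboxylate
Conditions: (R)-2-methyl-CBS-oxazaborolidine (0.5 equiv), catecholborane, toluene, −78 to −40 °C
Reagents that add atoms: none
Why: In this Corey–Bakshi–Shibata reduction the ketone binds anti to the quaternary C1 (large group) and hydride delivery within the (R)-catalyst complex sets 14S (hydroxyl cis to the ester, trans to the C15 methyl) under reagent control, while catecholborane leaves the trisubstituted alkene untouched at low temperature.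

Step 5
Reactants: 8 methyl (1R,2S,6S)-6-(dimethoxymethyl)-2-hydroxy-1,5-dimethylcyclohex-4-ene-1-carboxylate
Product: 10 1-[(1R,2S,6S)-6-(dimethoxymethyl)-2-hydroxy-1,5-dimethylcyclohex-4-en-1-yl]ethan-1-one, via α-silyl ketone 9 (not isolated)
Conditions: LiCH2SiMe3 (3.3 equiv), pentane/THF, 0 °C; then MeOH
Reagents that add atoms: (trimethylsilyl)methyllithium, [Li]C[Si](C)(C)C
Why: Acylation of (trimethylsilyl)methyllithium by the hindered ester stops at the ketone because α-silyl ketone 9 is held as its enolate, and methanolysis of the carbon–silicon bond then gives the methyl ketone (C3) without touching the acetal or C14.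

Step 6
Reactants: 10 1-[(1R,2S,6S)-6-(dimethoxymethyl)-2-hydroxy-1,5-dimethylcyclohex-4-en-1-yl]ethan-1-one
Product: 11 (1S,5S,6R)-6-acetyl-5-(dimethoxymethyl)-4,6-dimethylcyclohex-3-en-1-yl acetate
Conditions: Ac2O, DMAP, pyridine, CH2Cl2, rt
Reagents that add atoms: acetic anhydride, CC(=O)OC(C)=O
Why: DMAP-catalysed acetylation installs the final C14 acetate and removes the β-hydroxy ketone that could otherwise undergo retro-aldol cleavage.

Step 7
Reactants: 11 (1S,5S,6R)-6-acetyl-5-(dimethoxymethyl)-4,6-dimethylcyclohex-3-en-1-yl acetate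
Product: 12 (1S,5S,6R)-6-acetyl-5-formyl-4,6-dimethylcyclohex-3-en-1-yl acetate
Conditions: 10% aqueous oxalic acid on SiO2, CH2Cl2, rt
Reagents that add atoms: water, O
Why: Mild heterogeneous acetal hydrolysis frees the C9 aldehyde under conditions too weak to epimerise C10 or to move the C11=C12 alkene into conjugation.

Step 8
Reactants: 13 3,3-diethoxyprop-1-ene (acrolein diethyl acetal)
Product: 15 2-bromo-3,3-diethoxyprop-1-ene, via 2,3-dibromo-1,1-diethoxypropane 14 (not isolated)
Conditions: Br2, CH2Cl2, −78 °C; then KOtBu (1.05 equiv), THF, 0 °C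
Reagents that add atoms: bromine, BrBr
Why: Bromine addition followed by E2 loss of HBr through the acidified hydrogen on the CHBr carbon gives the 2-bromoalkene, a known dehydrobromination of this dibromo acetal.

Step 9
Reactants: 12 (1S,5S,6R)-6-acetyl-5-formyl-4,6-dimethylcyclohex-3-en-1-yl acetate; 15 2-bromo-3,3-diethoxyprop-1-ene
Product: 16 (1S,5S,6R)-6-acetyl-5-[(1R)-3,3-diethoxy-1-hydroxy-2-methylidenepropyl]-4,6-dimethylcyclohex-3-en-1-yl acetate
Conditions: CrCl2 (6 equiv), NiCl2 (5 mol%), DMF, rt
Reagents that add atoms: none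
Why: In this Nozaki–Hiyama–Kishi coupling the alkenylchromium species adds only to the aldehyde (methyl ketone and acetate are inert) and, with the quaternary C1 as the large group anti to the nucleophile (Felkin–Anh), should give the 9R alcohol.

Step 10
Reactants: 16 (1S,5S,6R)-6-acetyl-5-[(1R)-3,3-diethoxy-1-hydroxy-2-methylidenepropyl]-4,6-dimethylcyclohex-3-en-1-yl acetate
Product: 17 (1S,5S,6R)-5-[(1R)-1-acetoxy-3,3-diethoxy-2-methylidenepropyl]-6-acetyl-4,6-dimethylcyclohex-3-en-1-yl acetate
Conditions: Ac2O, DMAP, pyridine, CH2Cl2, rt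
Reagents that add atoms: acetic anhydride, CC(=O)OC(C)=O
Why: Acetylation puts the final C9 acetate in place and differentiates O9 from the O7 hydroxyl that is made later.

Step 11
Reactants: 17 (1S,5S,6R)-5-[(1R)-1-acetoxy-3,3-diethoxy-2-methylidenepropyl]-6-acetyl-4,6-dimethylcyclohex-3-en-1-yl acetate
Product: 18 (1S,5S,6R)-5-[(1R)-1-acetoxy-2-formylprop-2-en-1-yl]-6-acetyl-4,6-dimethylcyclohex-3-en-1-yl acetate
Conditions: PPTS, acetone/H2O, 40 °C
Reagents that add atoms: water, O
Why: Acid-catalysed hydrolysis of the allylic diethyl acetal is fast and gives the non-enolisable 2-substituted acrolein (C7 aldehyde) without affecting the acetates.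

Step 12
Reactants: 18 (1S,5S,6R)-5-[(1R)-1-acetoxy-2-formylprop-2-en-1-yl]-6-acetyl-4,6-dimethylcyclohex-3-en-1-yl acetate; 19 triethyl(prop-2-yn-1-yloxy)silane
Product: 20 (1S,5S,6R)-5-[(1R,3S)-1-acetoxy-3-hydroxy-2-methylidene-6-(triethylsilyloxy)hex-4-yn-1-yl]-6-acetyl-4,6-dimethylcyclohex-3-en-1-yl acetate
Conditions: Me2Zn, (S,S)-ProPhenol (20 mol%), Ph3PO (40 mol%), toluene, 4 °C
Reagents that add atoms: none
Why: In this zinc–ProPhenol asymmetric alkynylation the zinc alkynylide adds 1,2 to the enal under ligand control to set 7S, the hindered methyl ketone and the esters being inert to alkynylzinc species.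

Step 13
Reactants: 20 (1S,5S,6R)-5-[(1R,3S)-1-acetoxy-3-hydroxy-2-methylidene-6-(triethylsilyloxy)hex-4-yn-1-yl]-6-acetyl-4,6-dimethylcyclohex-3-en-1-yl acetate
Product: 21 spiro-epoxide of 20 at C8 (7S,9R)
Conditions: VO(acac)2 (5 mol%), t-BuOOH, CH2Cl2, 0 °C
Reagents that add atoms: tert-butyl hydroperoxide, CC(C)(C)OO
Why: Vanadium-catalysed hydroxyl-directed epoxidation touches only the 1,1-disubstituted alkene allylic to the C7 hydroxyl, leaving the ring alkene and the alkyne, and the configuration of the new oxirane carbon does not matter because it is destroyed in step 15.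

Step 14
Reactants: 21 spiro-epoxide of 20 at C8 (7S,9R)
Product: 22 O7-acrylate of epoxide 21
Conditions: acryloyl chloride, i-Pr2NEt, CH2Cl2, −20 °C
Reagents that add atoms: acryloyl chloride, C=CC(Cl)=O
Why: O-Acylation of the only free hydroxyl attaches the three lactone carbons C17–C19 as an acrylate.

Step 15
Reactants: 22 O7-acrylate of epoxide 21
Product: 24 (1S,5S,6R)-5-[(1R,3S)-1-acetoxy-3-(acryloyloxy)-6-hydroxy-2-oxohex-4-yn-1-yl]-6-acetyl-4,6-dimethylcyclohex-3-en-1-yl acetate, via glycol 23 (not isolated)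
Conditions: H5IO6, THF/H2O (4:1), 0 °C to rt
Reagents that add atoms: water, O
Why: Periodic acid opens the oxirane at its tertiary carbon to glycol 23 and cleaves it (Malaprade reaction) to the C8 ketone and formaldehyde without touching any alkene, the O7 and O9 esters preventing cleavage of the neighbouring carbon–carbon bonds while the same aqueous acid hydrolyses the primary triethylsilyl ether.

Step 16
Reactants: 24 (1S,5S,6R)-5-[(1R,3S)-1-acetoxy-3-(acryloyloxy)-6-hydroxy-2-oxohex-4-yn-1-yl]-6-acetyl-4,6-dimethylcyclohex-3-en-1-yl acetate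
Product: 25 alkynyl β-hydroxy-α-methyl-γ-lactone (lactone C7/C8/C17/C19 closed; stereocentres arranged as in 31)
Conditions: [(Ph3P)CuH]6 (0.6 equiv), toluene/THF, −40 to 0 °C; aqueous NH4Cl
Reagents that add atoms: none
Why: In this copper hydride reductive aldol cyclization, conjugate reduction of the acrylate gives a (Z)-copper enolate that adds to the C8 ketone through a chelated chair-like transition state (five-membered ring closure), placing the C8 hydroxyl and the C18 methyl cis and the C9 branch trans to the alkynyl group on C7, as in the target.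

Step 17
Reactants: 25 alkynyl β-hydroxy-α-methyl-γ-lactone
Product: 27 (Z)-alkenyl iodide (iodine on C5 cis to C7), via alkenylstannane 26 (not isolated)
Conditions: Bu3SnH, [Cp*RuCl]4 (2.5 mol%), CH2Cl2, rt; then I2, 0 °C
Reagents that add atoms: iodine, II
Why: Hydroxyl-directed ruthenium-catalysed trans-hydrostannation delivers tin to C5 (proximal to the C16 hydroxyl) and hydrogen to C6 on opposite sides, and iododestannylation with retention gives the (Z)-alkenyl iodide in which C7 and the future C4 are cis.

Step 18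
Reactants: 27 (Z)-alkenyl iodide
Product: 28 (Z)-enal (C4 formyl group on C5 cis to C7)
Conditions: Pd(PPh3)4 (5 mol%), CO (1 atm), Bu3SnH (slow addition), THF, 50 °C
Reagents that add atoms: carbon monoxide, [C-]#[O+]
Why: Palladium-catalysed reductive carbonylation (Stille formylation) converts the alkenyl iodide into the enal with retention of alkene geometry, oxidative addition to the carbon–iodine bond being faster than ionisation of the allylic lactone.

Step 19
Reactants: 28 (Z)-enal
Product: 29 macrocyclic β-hydroxy ketone (4R hydroxyl; C2 ketone; ten-membered ring closed)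
Conditions: Bu2BOTf (4 equiv), i-Pr2NEt (5 equiv), CH2Cl2 (1 mM), −78 to −20 °C; pH 7 buffer/MeOH
Reagents that add atoms: none
Why: In this boron-mediated intramolecular aldol the methyl ketone (enolisable only at C3) gives a boron enolate that adds irreversibly to the C4 enal at high dilution to close the ten-membered ring, the rigid (Z)-alkene and lactone exposing the enal face expected to lead to the 4R alcohol (macrocyclic stereocontrol).

Step 20
Reactants: 29 macrocyclic β-hydroxy ketone
Product: 30 4-O-butyryl 2R-hydroxy macrocycle (2,16-dideacetyl target)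
Conditions: SmI2 (0.3 equiv), butanal (8 equiv), THF, −10 °C
Reagents that add atoms: butanal, CCCC=O
Why: In this Evans–Tishchenko reduction the samarium-bound hemiacetal formed from butanal and the C4 hydroxyl delivers hydride intramolecularly to the C2 ketone, giving the 2,4-anti diol with the butyrate already on O4 and a free 2R hydroxyl.

Step 21
Reactants: 30 4-O-butyryl 2R-hydroxy macrocycle
Product: 31 CNP0290502.1
Conditions: Ac2O, pyridine, DMAP (catalytic), CH2Cl2, 0 °C to rt
Reagents that add atoms: acetic anhydride, CC(=O)OC(C)=O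
Why: Acetylation of the secondary C2 and primary C16 hydroxyls completes the ester pattern, the hindered tertiary C8 hydroxyl being expected to remain free.

Compound list
1 | 2,2-dimethoxyacetaldehyde | COC(OC)C=O | starting material
2 | 2-(triphenylphosphoranylidene)propanal | CC(C=O)=P(c1ccccc1)(c1ccccc1)c1ccccc1 | starting material
3 | (E)-4,4-dimethoxy-2-methylbut-2-enal | O=C/C(C)=C/C(OC)OC | intermediate
4 | methyl 2-methyl-3-oxobutanoate | CC(=O)C(C)C(=O)OC | starting material
5 | methyl (2R,3S,4S)-2-acetyl-3-(dimethoxymethyl)-2,4-dimethyl-5-oxopentanoate (Michael adduct; C4 not controlled) | COC(=O)[C@@](C)(C(C)=O)[C@@H](C(OC)OC)[C@H](C)C=O | intermediate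
6 | methyl (1R,5R,6S)-6-(dimethoxymethyl)-1,5-dimethyl-2-oxocyclohex-3-ene-1-carboxylate | COC(=O)[C@@]1(C)C(=O)C=C[C@@H](C)[C@@H]1C(OC)OC | intermediate
7 | methyl (1R,6S)-6-(dimethoxymethyl)-1,5-dimethyl-2-oxocyclohex-4-ene-1-carboxylate | COC(=O)[C@@]1(C)C(=O)CC=C(C)[C@@H]1C(OC)OC | intermediate
8 | methyl (1R,2S,6S)-6-(dimethoxymethyl)-2-hydroxy-1,5-dimethylcyclohex-4-ene-1-carboxylate | COC(=O)[C@@]1(C)[C@@H](O)CC=C(C)[C@@H]1C(OC)OC | intermediate
9 | 1-[(1R,2S,6S)-6-(dimethoxymethyl)-2-hydroxy-1,5-dimethylcyclohex-4-en-1-yl]-2-(trimethylsilyl)ethan-1-one | C[Si](C)(C)CC(=O)[C@@]1(C)[C@@H](O)CC=C(C)[C@@H]1C(OC)OC | intermediate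
10 | 1-[(1R,2S,6S)-6-(dimethoxymethyl)-2-hydroxy-1,5-dimethylcyclohex-4-en-1-yl]ethan-1-one | CC(=O)[C@@]1(C)[C@@H](O)CC=C(C)[C@@H]1C(OC)OC | intermediate
11 | (1S,5S,6R)-6-acetyl-5-(dimethoxymethyl)-4,6-dimethylcyclohex-3-en-1-yl acetate | CC(=O)[C@@]1(C)[C@@H](OC(C)=O)CC=C(C)[C@@H]1C(OC)OC | intermediate
12 | (1S,5S,6R)-6-acetyl-5-formyl-4,6-dimethylcyclohex-3-en-1-yl acetate | CC(=O)[C@@]1(C)[C@@H](OC(C)=O)CC=C(C)[C@@H]1C=O | intermediate
13 | 3,3-diethoxyprop-1-ene (acrolein diethyl acetal) | C=CC(OCC)OCC | starting material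
14 | 2,3-dibromo-1,1-diethoxypropane | BrCC(Br)C(OCC)OCC | intermediate
15 | 2-bromo-3,3-diethoxyprop-1-ene | C=C(Br)C(OCC)OCC | intermediate
16 | (1S,5S,6R)-6-acetyl-5-[(1R)-3,3-diethoxy-1-hydroxy-2-methylidenepropyl]-4,6-dimethylcyclohex-3-en-1-yl acetate | CC(=O)[C@@]1(C)[C@@H](OC(C)=O)CC=C(C)[C@@H]1[C@@H](O)C(=C)C(OCC)OCC | intermediate
17 | (1S,5S,6R)-5-[(1R)-1-acetoxy-3,3-diethoxy-2-methylidenepropyl]-6-acetyl-4,6-dimethylcyclohex-3-en-1-yl acetate | CC(=O)[C@@]1(C)[C@@H](OC(C)=O)CC=C(C)[C@@H]1[C@@H](OC(C)=O)C(=C)C(OCC)OCC | intermediate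
18 | (1S,5S,6R)-5-[(1R)-1-acetoxy-2-formylprop-2-en-1-yl]-6-acetyl-4,6-dimethylcyclohex-3-en-1-yl acetate | CC(=O)[C@@]1(C)[C@@H](OC(C)=O)CC=C(C)[C@@H]1[C@@H](OC(C)=O)C(=C)C=O | intermediate
19 | triethyl(prop-2-yn-1-yloxy)silane | C#CCO[Si](CC)(CC)CC | starting material
20 | (1S,5S,6R)-5-[(1R,3S)-1-acetoxy-3-hydroxy-2-methylidene-6-(triethylsilyloxy)hex-4-yn-1-yl]-6-acetyl-4,6-dimethylcyclohex-3-en-1-yl acetate | CC(=O)[C@@]1(C)[C@@H](OC(C)=O)CC=C(C)[C@@H]1[C@@H](OC(C)=O)C(=C)[C@@H](O)C#CCO[Si](CC)(CC)CC | intermediate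
21 | spiro-epoxide of 20 (C8=CH2 converted into an oxirane; oxirane carbon C8 of either configuration; 7S,9R) | CC(=O)[C@@]1(C)[C@@H](OC(C)=O)CC=C(C)[C@@H]1[C@@H](OC(C)=O)C2(CO2)[C@@H](O)C#CCO[Si](CC)(CC)CC | intermediate
22 | O7-acrylate of epoxide 21 | CC(=O)[C@@]1(C)[C@@H](OC(C)=O)CC=C(C)[C@@H]1[C@@H](OC(C)=O)C2(CO2)[C@@H](OC(=O)C=C)C#CCO[Si](CC)(CC)CC | intermediate
23 | glycol from 22 (C8 tertiary OH and CH2OH; silyl ether hydrolysed; C8 of either configuration) | CC(=O)[C@@]1(C)[C@@H](OC(C)=O)CC=C(C)[C@@H]1[C@@H](OC(C)=O)C(O)(CO)[C@@H](OC(=O)C=C)C#CCO | intermediate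
24 | (1S,5S,6R)-5-[(1R,3S)-1-acetoxy-3-(acryloyloxy)-6-hydroxy-2-oxohex-4-yn-1-yl]-6-acetyl-4,6-dimethylcyclohex-3-en-1-yl acetate | CC(=O)[C@@]1(C)[C@@H](OC(C)=O)CC=C(C)[C@@H]1[C@@H](OC(C)=O)C(=O)[C@@H](OC(=O)C=C)C#CCO | intermediate
25 | alkynyl lactone: β-hydroxy-α-methyl-γ-butyrolactone (C7, C8, C17, C19) bearing the 3-hydroxyprop-1-ynyl group on C7 and the acetoxy(cyclohexenyl)methyl group on C8; stereocentres arranged as in 31 | CC(=O)[C@@]1(C)[C@@H](OC(C)=O)CC=C(C)[C@@H]1[C@@H](OC(C)=O)[C@@]2(O)[C@H](C#CCO)OC(=O)[C@@H]2C | intermediate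
26 | (Z)-alkenylstannane from 25 (SnBu3 on C5 cis to C7; H on C6) | CC(=O)[C@@]1(C)[C@@H](OC(C)=O)CC=C(C)[C@@H]1[C@@H](OC(C)=O)[C@@]2(O)[C@H](/C=C(\[Sn](CCCC)(CCCC)CCCC)CO)OC(=O)[C@@H]2C | intermediate
27 | (Z)-alkenyl iodide (iodine on C5 cis to C7) | CC(=O)[C@@]1(C)[C@@H](OC(C)=O)CC=C(C)[C@@H]1[C@@H](OC(C)=O)[C@@]2(O)[C@H](/C=C(\I)CO)OC(=O)[C@@H]2C | intermediate
28 | (Z)-enal (C4 formyl on C5 cis to C7; free 8-OH and 16-OH; C2 methyl ketone) | CC(=O)[C@@]1(C)[C@@H](OC(C)=O)CC=C(C)[C@@H]1[C@@H](OC(C)=O)[C@@]2(O)[C@H](/C=C(\C=O)CO)OC(=O)[C@@H]2C | intermediate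
29 | macrocyclic β-hydroxy ketone (4R-OH, C2 ketone, 9- and 14-acetates, free 8-OH and 16-OH; other stereocentres as in 31) | O[C@@H]1CC(=O)[C@@]2(C)[C@@H](OC(C)=O)CC=C(C)[C@@H]2[C@@H](OC(C)=O)[C@@]2(O)[C@H](/C=C\1CO)OC(=O)[C@@H]2C | intermediate
30 | 4-O-butyryl 2R-hydroxy macrocycle (2,16-dideacetyl target) | CCCC(=O)O[C@@H]1C[C@@H](O)[C@@]2(C)[C@@H](OC(C)=O)CC=C(C)[C@@H]2[C@@H](OC(C)=O)[C@@]2(O)[C@H](/C=C\1CO)OC(=O)[C@@H]2C | intermediate
31 | CNP0290502.1 (1R,2R,4R,5Z,7S,8S,9R,10S,14S,17R) | CCCC(=O)O[C@@H]1C[C@@H](OC(C)=O)[C@@]2(C)[C@@H](OC(C)=O)CC=C(C)[C@@H]2[C@@H](OC(C)=O)[C@@]2(O)[C@H](/C=C\1COC(C)=O)OC(=O)[C@@H]2C | target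

Total step count: 21. Longest linear sequence: 20 steps (steps 1–7 and 9–21; step 8 prepares coupling partner 15).

Steps most likely to fail

Step 2. The fully substituted enolate may add too slowly to the α-methyl enal, so that retro-Michael equilibration and weak facial discrimination erode the C1/C10 relationship.

Step 19. Closure of the strained ten-membered ring may lose out to intermolecular aldol addition or retro-aldol opening, and the face of the enal may not be differentiated. The fallback sets out from compound 28 and returns at compound 29. Selective α-bromination of the methyl ketone (PhNMe3Br3, THF, 0 °C) gives the bromomethyl ketone F1. SmI2 (THF, −78 °C, high dilution) then generates the samarium enolate, which closes the ring in an irreversible, chelated intramolecular Reformatsky reaction.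

Step 4. Hydride may be delivered to the more accessible face of the ring (anti to a pseudo-axial C10 substituent) against the catalyst, giving the C14 epimer. The fallback sets out from compound 7 and returns at compound 8. The small-molecule reductant is replaced by a Prelog-selective NADPH-dependent ketoreductase (i-PrOH recycling, pH 7 buffer/DMSO, 30 °C), in which the enzyme pocket rather than the accessibility of the ring face fixes 14S. This fallback makes no new compound (F0).

Further compounds
F1 | step 19 | bromomethyl ketone (C3-bromo derivative of 28) | O=C(CBr)[C@@]1(C)[C@@H](OC(C)=O)CC=C(C)[C@@H]1[C@@H](OC(C)=O)[C@@]2(O)[C@H](/C=C(\C=O)CO)OC(=O)[C@@H]2C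
F0 | step 4 | none | none
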